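## Retrosynthetic overview

1. Target 18 ⇐ octabenzyl, C8-bromo dimer 17 by one hydrogenolysis (eight benzyl ethers and the blocking bromine).
2. The all-cis C3/C4 array is relayed from C2: hydride addition to ketone 16 anti to both aryl groups sets C3; hydroboration of 4-aryl-flav-3-ene 13 anti to the C2 aryl sets C4.
3. The interflavan C4–C6 bond is made as an sp2–sp2 bond by Negishi coupling of flav-3-en-4-yl triflate 5 with the C6-zinc reagent of C8-bromo-blocked pentabenzylcatechin. The usual C4 carbocation plus catechin Friedel–Crafts coupling is avoided because it favours 3,4-trans products and C8/C6 mixtures.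
4. Triflate 5 ⇐ (2S)-flavanone 4 ⇐ catalytic asymmetric conjugate arylation of 7-benzyloxychromone, the only stereocentre made from achiral material.
5. Ring order: rings A and C of the upper unit come fused in the chromone and ring B is attached in step 2; all rings of the lower unit come from (+)-catechin; no ring is closed later.

Assumption: (R)-t-BuPyOX is taken as the ligand antipode that gives the (2S)-flavanone, by analogy with the facial sense of this catalyst on cyclic enones; if the sense is opposite the (S)-ligand is used, and any minor enantiomer is removed as a diastereomer after step 8.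

The target is (2R,3R,4S) in the upper unit (2,3-cis-3,4-cis, all three substituents on one face) and (2R,3S) in the lower unit, linked C4→C6.

## Route

**Step 1**
Reactants: 1 7-hydroxy-4H-chromen-4-one
Product: 2 7-(benzyloxy)-4H-chromen-4-one
Conditions: BnBr, K2CO3, DMF, rt
Reagents that add atoms: benzyl bromide, BrCc1ccccc1
Why: Williamson etherification of the acidic 7-phenol; no stereocentre is involved.

**Step 2**
Reactants: 2 7-(benzyloxy)-4H-chromen-4-one; 3 [3,4-bis(benzyloxy)phenyl]boronic acid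
Product: 4 (2S)-7-(benzyloxy)-2-[3,4-bis(benzyloxy)phenyl]chroman-4-one
Conditions: Pd(OCOCF3)2 (5 mol %), (R)-t-BuPyOX (6 mol %), NH4PF6 (30 mol %), H2O (5 equiv), ClCH2CH2Cl, 60 °C
Reagents that add atoms: none
Why: Asymmetric conjugate addition of an arylboronic acid to a chromone (Hayashi–Miyaura type, cationic palladium/PyOX), in which the chiral aryl-palladium species carbopalladates one face of the enone and water protonates the palladium enolate, so C2 is set as S without a free basic enolate that could ring-open to the chalcone.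

**Step 3**
Reactants: 4 (2S)-7-(benzyloxy)-2-[3,4-bis(benzyloxy)phenyl]chroman-4-one
Product: 5 (2S)-7-(benzyloxy)-2-[3,4-bis(benzyloxy)phenyl]-2H-chromen-4-yl trifluoromethanesulfonate
Conditions: Tf2O, 2,6-di-tert-butyl-4-methylpyridine, CH2Cl2, 0 °C → rt, dark
Reagents that add atoms: trifluoromethanesulfonic anhydride, O=S(=O)(OS(=O)(=O)C(F)(F)F)C(F)(F)F
Why: Enol triflate formation by O-triflation of the ketone and loss of H-3 to the hindered pyridine, which avoids a metal enolate and its retro-oxa-Michael opening, so C2 is untouched.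

**Step 4**
Reactants: 6 (+)-catechin
Product: 7 (2R,3S)-5,7-bis(benzyloxy)-2-[3,4-bis(benzyloxy)phenyl]chroman-3-ol
Conditions: BnBr, K2CO3, DMF, 0 °C → rt
Reagents that add atoms: benzyl bromide, BrCc1ccccc1
Why: Williamson etherification in which K2CO3 deprotonates only the four phenols, leaving the secondary alcohol and both stereocentres unchanged.

**Step 5**
Reactants: 7 (2R,3S)-5,7-bis(benzyloxy)-2-[3,4-bis(benzyloxy)phenyl]chroman-3-ol
Product: 8 (2R,3S)-3,5,7-tris(benzyloxy)-2-[3,4-bis(benzyloxy)phenyl]chromane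
Conditions: NaH, BnBr, Bu4NI (cat.), THF, 0 °C → rt
Reagents that add atoms: benzyl bromide, BrCc1ccccc1
Why: Williamson etherification of the secondary alkoxide, which masks the 3-OH against the organometallic of step 8 and the oxidation of step 10 without touching C2 or C3.

**Step 6**
Reactants: 8 (2R,3S)-3,5,7-tris(benzyloxy)-2-[3,4-bis(benzyloxy)phenyl]chromane
Product: 9 (2R,3S)-3,5,7-tris(benzyloxy)-2-[3,4-bis(benzyloxy)phenyl]-8-bromochromane
Conditions: NBS (1.0 equiv), CH2Cl2, −78 °C → rt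
Reagents that add atoms: N-bromosuccinimide, O=C1CCC(=O)N1Br
Why: Electrophilic aromatic bromination goes to C8, the most nucleophilic position of the phloroglucinol-type ring A of benzylated catechins, and so blocks that position.

**Step 7**
Reactants: 9 (2R,3S)-3,5,7-tris(benzyloxy)-2-[3,4-bis(benzyloxy)phenyl]-8-bromochromane
Product: 10 (2R,3S)-3,5,7-tris(benzyloxy)-2-[3,4-bis(benzyloxy)phenyl]-8-bromo-6-iodochromane
Conditions: NIS, CF3CO2H (cat.), CH2Cl2/MeCN, 0 °C, dark
Reagents that add atoms: N-iodosuccinimide, O=C1CCC(=O)N1I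
Why: Electrophilic aromatic iodination at C6, the only free position of ring A and activated by three oxygen donors, which is far more reactive than the dibenzyloxyphenyl ring B.

**Step 8**
Reactants: 10 (2R,3S)-3,5,7-tris(benzyloxy)-2-[3,4-bis(benzyloxy)phenyl]-8-bromo-6-iodochromane; 5 (2S)-7-(benzyloxy)-2-[3,4-bis(benzyloxy)phenyl]-2H-chromen-4-yl trifluoromethanesulfonate
Product: 13 (2S)-7-(benzyloxy)-2-[3,4-bis(benzyloxy)phenyl]-4-[(2R,3S)-3,5,7-tris(benzyloxy)-2-[3,4-bis(benzyloxy)phenyl]-8-bromochroman-6-yl]-2H-chromene, via arylmagnesium chloride 11 (not isolated), via arylzinc chloride 12 (not isolated)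
Conditions: 10, i-PrMgCl·LiCl, THF, −20 → 0 °C; ZnCl2, 0 °C → rt; then 5, Pd(PPh3)4 (5 mol %), THF, 50 °C, dark
Reagents that add atoms: none
Why: Iodine–magnesium exchange is selective for C–I over the hindered C–Br, and after transmetallation to zinc a Negishi cross-coupling (zerovalent palladium inserts into the alkenyl C–OTf bond much faster than into the di-ortho-substituted electron-rich aryl bromide) forges the interflavan bond with unambiguous 4→6 connectivity, creating no stereocentre and leaving C2 intact.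

**Step 9**
Reactants: 13 (2S)-7-(benzyloxy)-2-[3,4-bis(benzyloxy)phenyl]-4-[(2R,3S)-3,5,7-tris(benzyloxy)-2-[3,4-bis(benzyloxy)phenyl]-8-bromochroman-6-yl]-2H-chromene
Product: 15 (2R,3S,4S)-7-(benzyloxy)-2-[3,4-bis(benzyloxy)phenyl]-4-[(2R,3S)-3,5,7-tris(benzyloxy)-2-[3,4-bis(benzyloxy)phenyl]-8-bromochroman-6-yl]chroman-3-ol (2,3-trans-3,4-trans), via alkylborane 14 (not isolated)
Conditions: BH3·THF, THF, 0 °C → rt; then NaOH aq, H2O2, 0 °C → rt
Reagents that add atoms: hydrogen peroxide, OO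
Why: Brown hydroboration–oxidation adds H and B syn across C3=C4 on the face opposite the C2 aryl with boron at the less substituted C3, so H-4 enters anti to the C2 aryl (the C4 aryl ends up cis to it, 4S) and oxidation with retention gives the 3-OH trans to both aryls.

**Step 10**
Reactants: 15 (2R,3S,4S)-7-(benzyloxy)-2-[3,4-bis(benzyloxy)phenyl]-4-[(2R,3S)-3,5,7-tris(benzyloxy)-2-[3,4-bis(benzyloxy)phenyl]-8-bromochroman-6-yl]chroman-3-ol
Product: 16 (2R,4S)-7-(benzyloxy)-2-[3,4-bis(benzyloxy)phenyl]-4-[(2R,3S)-3,5,7-tris(benzyloxy)-2-[3,4-bis(benzyloxy)phenyl]-8-bromochroman-6-yl]chroman-3-one (2,4-cis)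
Conditions: Dess–Martin periodinane, pyridine, CH2Cl2, 0 °C → rt; used crude
Reagents that add atoms: none
Why: Dess–Martin oxidation of the secondary alcohol under buffered, non-enolising conditions removes only the C3 stereocentre and keeps the 2,4-cis diaryl arrangement set in step 9.

**Step 11**
Reactants: 16 (2R,4S)-7-(benzyloxy)-2-[3,4-bis(benzyloxy)phenyl]-4-[(2R,3S)-3,5,7-tris(benzyloxy)-2-[3,4-bis(benzyloxy)phenyl]-8-bromochroman-6-yl]chroman-3-one
Product: 17 (2R,3R,4S)-7-(benzyloxy)-2-[3,4-bis(benzyloxy)phenyl]-4-[(2R,3S)-3,5,7-tris(benzyloxy)-2-[3,4-bis(benzyloxy)phenyl]-8-bromochroman-6-yl]chroman-3-ol (2,3-cis-3,4-cis)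
Conditions: LiBH(s-Bu)3, THF, −78 °C; then H2O
Reagents that add atoms: none
Why: Substrate-controlled diastereoselective ketone reduction in which the bulky borohydride attacks C3 from the face opposite the two flanking cis aryl groups (the same sense as the known catechin-to-epicatechin ketone reduction), so the new hydroxyl is cis to both and C3 is set as R.

**Step 12**
Reactants: 17 (2R,3R,4S)-7-(benzyloxy)-2-[3,4-bis(benzyloxy)phenyl]-4-[(2R,3S)-3,5,7-tris(benzyloxy)-2-[3,4-bis(benzyloxy)phenyl]-8-bromochroman-6-yl]chroman-3-ol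
Product: 18 (2R,3R,4S)-2-(3,4-dihydroxyphenyl)-4-[(2R,3S)-2-(3,4-dihydroxyphenyl)-3,5,7-trihydroxychroman-6-yl]chromane-3,7-diol (CNP0141631.2)
Conditions: H2 (1 atm), Pd(OH)2/C, Et3N, THF/MeOH/H2O, rt
Reagents that add atoms: none
Why: Catalytic hydrogenolysis cleaves the eight benzyl ethers and the C8–Br bond (Et3N takes up HBr), while the cyclic benzylic ether and diarylmethine bonds of flavans survive these neutral conditions, so all five stereocentres are kept.

## Compound list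

1 | 7-hydroxy-4H-chromen-4-one | O=c1ccoc2cc(O)ccc12 | starting material
2 | 7-(benzyloxy)-4H-chromen-4-one | O=c1ccoc2cc(OCc3ccccc3)ccc12 | intermediate
3 | [3,4-bis(benzyloxy)phenyl]boronic acid | OB(O)c1ccc(OCc2ccccc2)c(OCc2ccccc2)c1 | starting material
4 | (2S)-7-(benzyloxy)-2-[3,4-bis(benzyloxy)phenyl]chroman-4-one | O=C1C[C@@H](c2ccc(OCc3ccccc3)c(OCc3ccccc3)c2)Oc2cc(OCc3ccccc3)ccc12 | intermediate
5 | (2S)-7-(benzyloxy)-2-[3,4-bis(benzyloxy)phenyl]-2H-chromen-4-yl trifluoromethanesulfonate | O=S(=O)(OC1=C[C@@H](c2ccc(OCc3ccccc3)c(OCc3ccccc3)c2)Oc2cc(OCc3ccccc3)ccc12)C(F)(F)F | intermediate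
6 | (+)-catechin, (2R,3S)-2-(3,4-dihydroxyphenyl)chromane-3,5,7-triol | O[C@H]1Cc2c(O)cc(O)cc2O[C@@H]1c1ccc(O)c(O)c1 | starting material
7 | (2R,3S)-5,7-bis(benzyloxy)-2-[3,4-bis(benzyloxy)phenyl]chroman-3-ol | c1c(OCc3ccccc3)cc2c(c1OCc1ccccc1)C[C@H](O)[C@@H](c1ccc(OCc3ccccc3)c(OCc3ccccc3)c1)O2 | intermediate
8 | (2R,3S)-3,5,7-tris(benzyloxy)-2-[3,4-bis(benzyloxy)phenyl]chromane | c1c(OCc3ccccc3)cc2c(c1OCc1ccccc1)C[C@H](OCc1ccccc1)[C@@H](c1ccc(OCc3ccccc3)c(OCc3ccccc3)c1)O2 | intermediate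
9 | (2R,3S)-3,5,7-tris(benzyloxy)-2-[3,4-bis(benzyloxy)phenyl]-8-bromochromane | c1c(OCc3ccccc3)c(Br)c2c(c1OCc1ccccc1)C[C@H](OCc1ccccc1)[C@@H](c1ccc(OCc3ccccc3)c(OCc3ccccc3)c1)O2 | intermediate
10 | (2R,3S)-3,5,7-tris(benzyloxy)-2-[3,4-bis(benzyloxy)phenyl]-8-bromo-6-iodochromane | Ic1c(OCc3ccccc3)c(Br)c2c(c1OCc1ccccc1)C[C@H](OCc1ccccc1)[C@@H](c1ccc(OCc3ccccc3)c(OCc3ccccc3)c1)O2 | intermediate
11 | [(2R,3S)-3,5,7-tris(benzyloxy)-2-[3,4-bis(benzyloxy)phenyl]-8-bromochroman-6-yl]magnesium chloride | Cl[Mg]c1c(OCc3ccccc3)c(Br)c2c(c1OCc1ccccc1)C[C@H](OCc1ccccc1)[C@@H](c1ccc(OCc3ccccc3)c(OCc3ccccc3)c1)O2 | intermediate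
12 | [(2R,3S)-3,5,7-tris(benzyloxy)-2-[3,4-bis(benzyloxy)phenyl]-8-bromochroman-6-yl]zinc chloride | Cl[Zn]c1c(OCc3ccccc3)c(Br)c2c(c1OCc1ccccc1)C[C@H](OCc1ccccc1)[C@@H](c1ccc(OCc3ccccc3)c(OCc3ccccc3)c1)O2 | intermediate
13 | (2S)-7-(benzyloxy)-2-[3,4-bis(benzyloxy)phenyl]-4-[(2R,3S)-3,5,7-tris(benzyloxy)-2-[3,4-bis(benzyloxy)phenyl]-8-bromochroman-6-yl]-2H-chromene | c1ccccc1COc1ccc2c(c1)O[C@H](c1ccc(OCc3ccccc3)c(OCc3ccccc3)c1)C=C2c1c(OCc3ccccc3)c(Br)c2c(c1OCc1ccccc1)C[C@H](OCc1ccccc1)[C@@H](c1ccc(OCc3ccccc3)c(OCc3ccccc3)c1)O2 | intermediate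
14 | alkylborane from 13: BH2 on C3 and H on C4, both on the face opposite the C2 aryl | c1ccccc1COc1ccc2c(c1)O[C@H](c1ccc(OCc3ccccc3)c(OCc3ccccc3)c1)[C@@H]([BH2])[C@@H]2c1c(OCc3ccccc3)c(Br)c2c(c1OCc1ccccc1)C[C@H](OCc1ccccc1)[C@@H](c1ccc(OCc3ccccc3)c(OCc3ccccc3)c1)O2 | intermediate
15 | (2R,3S,4S)-7-(benzyloxy)-2-[3,4-bis(benzyloxy)phenyl]-4-[(2R,3S)-3,5,7-tris(benzyloxy)-2-[3,4-bis(benzyloxy)phenyl]-8-bromochroman-6-yl]chroman-3-ol | c1ccccc1COc1ccc2c(c1)O[C@H](c1ccc(OCc3ccccc3)c(OCc3ccccc3)c1)[C@@H](O)[C@@H]2c1c(OCc3ccccc3)c(Br)c2c(c1OCc1ccccc1)C[C@H](OCc1ccccc1)[C@@H](c1ccc(OCc3ccccc3)c(OCc3ccccc3)c1)O2 | intermediate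
16 | (2R,4S)-7-(benzyloxy)-2-[3,4-bis(benzyloxy)phenyl]-4-[(2R,3S)-3,5,7-tris(benzyloxy)-2-[3,4-bis(benzyloxy)phenyl]-8-bromochroman-6-yl]chroman-3-one | c1ccccc1COc1ccc2c(c1)O[C@H](c1ccc(OCc3ccccc3)c(OCc3ccccc3)c1)C(=O)[C@@H]2c1c(OCc3ccccc3)c(Br)c2c(c1OCc1ccccc1)C[C@H](OCc1ccccc1)[C@@H](c1ccc(OCc3ccccc3)c(OCc3ccccc3)c1)O2 | intermediate
17 | (2R,3R,4S)-7-(benzyloxy)-2-[3,4-bis(benzyloxy)phenyl]-4-[(2R,3S)-3,5,7-tris(benzyloxy)-2-[3,4-bis(benzyloxy)phenyl]-8-bromochroman-6-yl]chroman-3-ol | c1ccccc1COc1ccc2c(c1)O[C@H](c1ccc(OCc3ccccc3)c(OCc3ccccc3)c1)[C@H](O)[C@@H]2c1c(OCc3ccccc3)c(Br)c2c(c1OCc1ccccc1)C[C@H](OCc1ccccc1)[C@@H](c1ccc(OCc3ccccc3)c(OCc3ccccc3)c1)O2 | intermediate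
18 | (2R,3R,4S)-2-(3,4-dihydroxyphenyl)-4-[(2R,3S)-2-(3,4-dihydroxyphenyl)-3,5,7-trihydroxychroman-6-yl]chromane-3,7-diol | Oc1ccc2c(c1)O[C@H](c1ccc(O)c(O)c1)[C@H](O)[C@@H]2c1c(O)cc2c(c1O)C[C@H](O)[C@@H](c1ccc(O)c(O)c1)O2 | target

## Step count and risks

Total step count: 12 (steps 1–3 for the upper fragment, steps 4–7 for the lower fragment, steps 8–12 after convergence).
Longest linear sequence: 9 steps (steps 4–12, from (+)-catechin).

The three steps most likely to fail:

Step 8 (Negishi coupling). The arylzinc is flanked by two benzyloxy groups, the bond formed is crowded, and the 2H-chromene must not ring-open or racemise. The fallback sets out from 10 and flavanone 4 and comes back at 13. Compound 10 is converted into the arylmagnesium chloride 11 as before, and 11 is added to the carbonyl group of 4 in the presence of LaCl3·2LiCl (THF, −20 → 0 °C; the lanthanum salt favours 1,2-addition over enolisation and ring opening). This gives the tertiary 4-arylflavan-4-ol F1 as a mixture of C4 epimers. Catalytic pyridinium p-toluenesulfonate in toluene at rt then removes water across C3–C4 through the doubly benzylic cation and returns 13.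

Step 9 (hydroboration). The trisubstituted alkene carries a twisted di-ortho-substituted aryl group and may react slowly or give reductive opening of the allylic ether. The fallback sets out from 13 and comes back at 16, bypassing 15 and step 10. Dimethyldioxirane (acetone, −40 °C) epoxidises C3=C4 on the face opposite the C2 aryl to give the 3,4-epoxyflavan F2. InCl3 (cat., CH2Cl2, −20 °C) then triggers a Meinwald rearrangement (ionisation at the doubly benzylic C4, suprafacial 1,2-shift of H-3) to the 2,4-trans 4-arylflavan-3-one F3. KN(SiMe3)2 (THF, −78 °C) converts F3 into the potassium enolate F4, which is protonated with 2,6-di-tert-butylphenol on the face opposite the C2 aryl to give the 2,4-cis ketone 16.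

Step 11 (hydride reduction). The C4–H of 16 is doubly benzylic and alpha to the ketone, so the basic borohydride may enolise instead of reduce, and the facial selectivity with the extra C4 aryl is not proven. The fallback sets out from 16 and comes back at 17 and makes no new compound (F0). It replaces the stoichiometric, substrate-controlled hydride by a catalyst-controlled transfer hydrogenation under dynamic kinetic resolution (Noyori–Ikariya type): RuCl(p-cymene)[(S,S)-TsDPEN] or its antipode, whichever is matched to the 2R centre, in HCO2H/Et3N at rt. This medium is non-basic toward the substrate, the labile C4 centre equilibrates through the enol, and α-aryl cyclic ketones are reduced to the cis aryl alcohols, which here is the all-cis alcohol 17.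

## Further compounds

F1 | step 8 | (2S)-7-(benzyloxy)-2-[3,4-bis(benzyloxy)phenyl]-4-[(2R,3S)-3,5,7-tris(benzyloxy)-2-[3,4-bis(benzyloxy)phenyl]-8-bromochroman-6-yl]chroman-4-ol, mixture of C4 epimers | c1ccccc1COc1ccc2c(c1)O[C@H](c1ccc(OCc3ccccc3)c(OCc3ccccc3)c1)CC2(O)c1c(OCc3ccccc3)c(Br)c2c(c1OCc1ccccc1)C[C@H](OCc1ccccc1)[C@@H](c1ccc(OCc3ccccc3)c(OCc3ccccc3)c1)O2
F2 | step 9 | 3,4-epoxide of 13 with the oxirane on the face opposite the C2 aryl | c1ccccc1COc1ccc2c(c1)O[C@H](c1ccc(OCc3ccccc3)c(OCc3ccccc3)c1)[C@H]4O[C@]42c1c(OCc3ccccc3)c(Br)c2c(c1OCc1ccccc1)C[C@H](OCc1ccccc1)[C@@H](c1ccc(OCc3ccccc3)c(OCc3ccccc3)c1)O2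
F3 | step 9 | (2R,4R)-7-(benzyloxy)-2-[3,4-bis(benzyloxy)phenyl]-4-[(2R,3S)-3,5,7-tris(benzyloxy)-2-[3,4-bis(benzyloxy)phenyl]-8-bromochroman-6-yl]chroman-3-one (2,4-trans) | c1ccccc1COc1ccc2c(c1)O[C@H](c1ccc(OCc3ccccc3)c(OCc3ccccc3)c1)C(=O)[C@H]2c1c(OCc3ccccc3)c(Br)c2c(c1OCc1ccccc1)C[C@H](OCc1ccccc1)[C@@H](c1ccc(OCc3ccccc3)c(OCc3ccccc3)c1)O2
F4 | step 9 | potassium C3–C4 enolate of F3 and 16 | c1ccccc1COc1ccc2c(c1)O[C@H](c1ccc(OCc3ccccc3)c(OCc3ccccc3)c1)C([O-])=C2c1c(OCc3ccccc3)c(Br)c2c(c1OCc1ccccc1)C[C@H](OCc1ccccc1)[C@@H](c1ccc(OCc3ccccc3)c(OCc3ccccc3)c1)O2.[K+]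
F0 | step 11 | none | none
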